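**Plan**

- Retrosynthesis first removes the two acetates, the C7 formyl group (from a C7 ketone through its C7=C8 enol triflate and CO) and the C2 methylidene group (from a C2 ketone).
- The cyclohexene C6–C7–C8–C9–C1–C10 is bridged from C6 to C1 by the chain C5–C4–C3–C2 and carries oxygen on C10 and a carbonyl-level C7. This meta-bridged, 1,3-dioxygenated ring is cut at C1–C10 and C8–C9 in one type 2 intramolecular Diels–Alder transform.
- The acyclic triene is cut at C1–C2 (vinyl Grignard on a Weinreb amide), C6–C7 (crossed Claisen on a thioester), C3–C4 (acetate aldol) and C5–C6 (imide enolate alkylation).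
- Forward: the chain is joined from (S)-citronellic acid in the order C5–C6, C3–C4, C6–C7, C1–C2. One cycloaddition then closes the six- and seven-membered rings together, followed by C2=CH2, the C7 aldehyde and the acetates.
- Stereochemistry: C1′ from citronellic acid; C5 by Evans alkylation; C4 by a reagent-controlled acetate aldol matched with Felkin–Anh control; C10 and C1 in the cycloaddition (E enol ether, tether, diene face chosen by C5); C6 by protonation of the bridgehead enol ether.

Key step: step 13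

Remark: locants C1–C10 (bicyclo[4.3.1]dec-7-ene numbering of the target) and C1′ (side-chain carbon on C5) are used for all intermediates; TBS = tert-butyldimethylsilyl; (S)-citronellic acid and (S)-HYTRA are assumed to be commercial in high enantiomeric purity.

Step 1
Reactants: 1 (S)-citronellic acid [(3S)-3,7-dimethyloct-6-enoic acid]; 2 (S)-4-benzyl-1,3-oxazolidin-2-one
Product: 4 (4S)-4-benzyl-3-[(3S)-3,7-dimethyloct-6-enoyl]-1,3-oxazolidin-2-one, via mixed pivalic anhydride 3 (not isolated)
Conditions: pivaloyl chloride, Et3N, THF, −20 °C; then 2, LiCl, −20 °C → rt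
Reagents that add atoms: none
Why: N-acylation of the oxazolidinone through the mixed pivalic anhydride is the standard racemisation-free way to load an Evans auxiliary, and no stereocentre is formed.

Step 2
Reactants: 4; 5 tert-butyl bromoacetate
Product: 7 tert-butyl (3S,4S)-3-{[(4S)-4-benzyl-2-oxo-1,3-oxazolidin-3-yl]carbonyl}-4,8-dimethylnon-7-enoate, via sodium Z-enolate 6 (not isolated)
Conditions: NaN(SiMe3)2, THF, −78 °C; then 5, −78 → −40 °C
Reagents that add atoms: none
Why: Evans asymmetric alkylation, in which the chelated Z-enolate is shielded on one face by the benzyl group so that the bromoacetate enters anti to it and sets C5 in the sense established for (S)-4-benzyl imides, the remote C1′ centre having little influence.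

Step 3
Reactants: 7
Product: 8 tert-butyl (3S,4S)-3-(hydroxymethyl)-4,8-dimethylnon-7-enoate
Conditions: LiBH4, MeOH (1 equiv), Et2O, 0 °C
Reagents that add atoms: none
Why: Reductive removal of the auxiliary, since LiBH4 reduces the activated exocyclic imide carbonyl to the primary alcohol at 0 °C while the tert-butyl ester and the C5 centre are untouched.

Step 4
Reactants: 8
Product: 9 tert-butyl (3S,4S)-3-formyl-4,8-dimethylnon-7-enoate
Conditions: Dess–Martin periodinane, NaHCO3, CH2Cl2, 0 °C → rt; used at once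
Reagents that add atoms: none
Why: Buffered Dess–Martin oxidation gives the α-branched aldehyde without acid or Lewis acid, which avoids epimerisation at C5 and the carbonyl-ene cyclisation typical of citronellal-type aldehydes.

Step 5
Reactants: 9; 10 (S)-2-hydroxy-1,2,2-triphenylethyl acetate [(S)-HYTRA]
Product: 12 6-tert-butyl 1-[(1S)-2-hydroxy-1,2,2-triphenylethyl] (3S,4S)-3-hydroxy-4-[(2S)-6-methylhept-5-en-2-yl]hexanedioate, via dilithiated HYTRA 11 (not isolated)
Conditions: 10, LiN(iPr)2 (2.1 equiv), THF, −78 → 0 °C; then 9, THF/2-methylbutane, −110 °C; aq. NH4Cl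
Reagents that add atoms: none
Why: HYTRA acetate aldol addition (Braun aldol), in which the doubly deprotonated (S)-acetate adds under reagent control to the aldehyde face that gives the (4S)-carbinol, reinforced by Felkin–Anh attack anti to the branched C1′ substituent (matched pair) and free of any Lewis acid.

Step 6
Reactants: 12
Product: 13 tert-butyl (3S,4S)-4-hydroxy-6-[methoxy(methyl)amino]-3-[(2S)-6-methylhept-5-en-2-yl]-6-oxohexanoate
Conditions: MeNH(OMe)·HCl, iPrMgCl, THF, −20 → 0 °C
Reagents that add atoms: N,O-dimethylhydroxylamine hydrochloride, CNOC.Cl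
Why: Ester aminolysis by the chloromagnesium amide of N,O-dimethylhydroxylamine (Weinreb amide formation) displaces the glycol auxiliary at low temperature while the hindered tert-butyl ester does not react.

Step 7
Reactants: 13
Product: 15 (3S,4S)-4-(TBSO)-6-[methoxy(methyl)amino]-3-[(2S)-6-methylhept-5-en-2-yl]-6-oxohexanoic acid, via silyl ether silyl ester 14 (not isolated)
Conditions: TBSOTf (3 equiv), 2,6-lutidine, CH2Cl2, −78 °C → rt; then K2CO3, MeOH–H2O, 0 °C; pH 4 work-up
Reagents that add atoms: tert-butyldimethylsilyl triflate, CC(C)(C)[Si](C)(C)OS(=O)(=O)C(F)(F)F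
Why: The silyl triflate silylates the C4 alcohol in the cold and, on warming in excess, converts the tert-butyl ester into the silyl ester with loss of isobutene (silyl triflate ester cleavage), after which carbonate methanolysis frees only the acid.

Step 8
Reactants: 15
Product: 16 S-phenyl (3S,4S)-4-(TBSO)-6-[methoxy(methyl)amino]-3-[(2S)-6-methylhept-5-en-2-yl]-6-oxohexanethioate
Conditions: PhSH, EDC·HCl, DMAP (cat.), CH2Cl2, 0 °C → rt
Reagents that add atoms: thiophenol, Sc1ccccc1
Why: Steglich-type carbodiimide thioesterification gives the aryl thioester, which makes the C6 methylene the most acidic position of the molecule.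

Step 9
Reactants: 16; 17 1-acetyl-1H-benzotriazole
Product: 18 S-phenyl (3R,4S)-2-acetyl-4-(TBSO)-6-[methoxy(methyl)amino]-3-[(2S)-6-methylhept-5-en-2-yl]-6-oxohexanethioate (C6 epimers and enol)
Conditions: MgBr2·OEt2, iPr2NEt, CH2Cl2, rt
Reagents that add atoms: none
Why: Soft-enolisation crossed Claisen condensation, in which MgBr2 and the amine base enolise only the thioester and the magnesium enolate is C-acylated by the acyl benzotriazole, so C7 and C8 are attached without a strong base that could eliminate the β-silyloxy amide; the new C6 centre is irrelevant because it becomes sp2.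

Step 10
Reactants: 18
Product: 19 (3S,4R)-5-formyl-3-(TBSO)-N-methoxy-N-methyl-4-[(2S)-6-methylhept-5-en-2-yl]-6-oxoheptanamide (chelated enol of the 2-formyl ketone)
Conditions: Et3SiH, palladium on carbon (Pd/C, 10%), acetone, rt
Reagents that add atoms: none
Why: Fukuyama reduction takes the thioester to the aldehyde oxidation level and stops there, sparing the Weinreb amide, the ketone and the trisubstituted alkene.

Step 11
Reactants: 19
Product: 21 (3S,4R)-3,6-bis(TBSO)-5-[(E)-(TBSO)methylidene]-N-methoxy-N-methyl-4-[(2S)-6-methylhept-5-en-2-yl]hept-6-enamide, via mono-silylated vinylogous ester 20 (not isolated)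
Conditions: TBSOTf (2.4 equiv), Et3N, Et2O, −78 → 0 °C; cold NaHCO3 work-up, filtration through Et3N-deactivated alumina
Reagents that add atoms: tert-butyldimethylsilyl triflate, CC(C)(C)[Si](C)(C)OS(=O)(=O)C(F)(F)F
Why: Double silylative enolisation of a 1,3-dicarbonyl compound, in which the second silyl triflate activates the vinylogous silyl ester and the amine removes a C8 proton; the C10=C6 bond should settle as E (silyloxy cis to C5, trans to C7) in the W-shaped bis(silyloxy)allyl cation because the other geometry forces 1,3-allylic strain between the C10 oxygen and the C7 substituents.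

Step 12
Reactants: 21; 22 vinylmagnesium bromide
Product: 24 (5S,6R)-5,8-bis(TBSO)-7-[(E)-(TBSO)methylidene]-6-[(2S)-6-methylhept-5-en-2-yl]nona-1,8-dien-3-one, via magnesium hemiaminal chelate 23 (not isolated)
Conditions: CH2=CHMgBr, THF, −78 → −20 °C; inverse quench into cold pH 7 phosphate buffer/Et2O; used at once
Reagents that add atoms: none
Why: Weinreb ketone synthesis, in which the Grignard reagent adds once to give a stable magnesium chelate that is inert to the silyl enol ethers and releases the vinyl ketone only on the cold neutral quench, where fast phase separation keeps the freed hydroxylamine from adding to the enone.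

Step 13
Reactants: 24
Product: 25 (1S,4S,5R,10S)-4,7,10-tris(TBSO)-5-[(2S)-6-methylhept-5-en-2-yl]bicyclo[4.3.1]dec-6-en-2-one
Conditions: toluene (0.005 M), BHT, 2,6-di-tert-butyl-4-methylpyridine (cat.), base-washed sealed vessel, 110 °C
Reagents that add atoms: none
Why: Thermal type 2 intramolecular Diels–Alder reaction, a concerted but asynchronous [4+2] cycloaddition in which the nucleophilic diene terminus C8 bonds to the enone β-carbon C9 ahead of the C10–C1 bond; the closest known reactions are the type 2 cycloadditions of 2-tethered dienes to vinyl ketones that give bridgehead-alkene bicyclo[4.3.1]decenones and the additions of 1,3-bis(silyloxy)dienes to enones. The six-membered ring (C10–C6–C7–C8–C9–C1) closes as the cycloadduct ring and the seven-membered ring (C1–C2–C3–C4–C5–C6–C10) closes as the tether bridge, the four-atom tether allowing only the meta orientation, which the polarisation of the diene also favours. C10 is controlled by the E enol ether, which puts its silyloxy group on the side of the four-carbon bridge, and C1 is tied to C10 by the tether, so the only selectivity needed is the diene face. That face is set by C5: in the reactive conformer C5–H lies in the diene plane next to the cis C10 silyloxy group (least 1,3-allylic strain), so C4 with the dienophile and the branched C1′ chain lie on opposite faces and the enone is delivered to the face that gives the (1S,10S) adduct. The bridgehead enol ether formed is strained but allowed (trans double bond within a nine-membered ring), and dilution, a radical inhibitor and a hindered base should suppress polymerisation and loss of the silyl enol ethers.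

Step 14
Reactants: 25
Product: 26 (1R,4S,5R,10S)-4,7,10-tris(TBSO)-2-methylidene-5-[(2S)-6-methylhept-5-en-2-yl]bicyclo[4.3.1]dec-6-ene
Conditions: Cp2TiMe2, toluene, 70 °C, dark
Reagents that add atoms: dimethyltitanocene, C[Ti](C)(C1C=CC=C1)C1C=CC=C1
Why: Petasis methylenation converts the only carbonyl group (C2) into the methylidene group under neutral conditions that neither eliminate the β-silyloxy group nor affect the silyl enol ether.

Step 15
Reactants: 26
Product: 27 (1R,4S,5R,6S,10S)-4,10-bis(TBSO)-2-methylidene-5-[(2S)-6-methylhept-5-en-2-yl]bicyclo[4.3.1]decan-7-one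
Conditions: Bu4NF (1.05 equiv), AcOH (1.2 equiv), THF, −40 → 0 °C
Reagents that add atoms: none
Why: Buffered fluoride cleaves the silyl enol ether much faster than the two secondary silyl ethers, and the strained bridgehead enol is protonated at C6 from the only accessible (outer) face, which fixes C6.

Step 16
Reactants: 27
Product: 29 (1R,4S,5R,6S,10S)-4,10-bis(TBSO)-2-methylidene-5-[(2S)-6-methylhept-5-en-2-yl]bicyclo[4.3.1]dec-7-en-7-yl trifluoromethanesulfonate, via potassium C7–C8 enolate 28 (not isolated)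
Conditions: KN(SiMe3)2, THF, −78 °C; then PhNTf2, −78 → 0 °C
Reagents that add atoms: N-phenylbis(trifluoromethanesulfonimide), O=S(=O)(N(c1ccccc1)S(=O)(=O)C(F)(F)F)C(F)(F)F
Why: Regioselective enol triflate formation, because kinetic deprotonation of the C7 ketone can occur only at C8 (the C6 bridgehead hydrogen is misaligned and would give the strained bridgehead enolate) and O-sulfonylation then fixes the C7=C8 double bond.

Step 17
Reactants: 29
Product: 30 (1R,4S,5R,6R,10S)-4,10-bis(TBSO)-2-methylidene-5-[(2S)-6-methylhept-5-en-2-yl]bicyclo[4.3.1]dec-7-ene-7-carbaldehyde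
Conditions: Pd(PPh3)4 (cat.), CO (1–3 atm), Bu3SnH (slow addition), LiCl, THF, 50 °C
Reagents that add atoms: carbon monoxide, [C-]#[O+]
Why: Palladium-catalysed reductive carbonylation of a vinyl triflate (Stille-type formylation), in which oxidative addition, CO insertion and hydride transfer from the slowly added tin hydride give the conjugated C7 aldehyde directly.

Step 18
Reactants: 30
Product: 31 (1R,4S,5R,6R,10S)-4,10-dihydroxy-2-methylidene-5-[(2S)-6-methylhept-5-en-2-yl]bicyclo[4.3.1]dec-7-ene-7-carbaldehyde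
Conditions: HF·pyridine, pyridine, THF, 0 °C → rt
Reagents that add atoms: none
Why: Buffered HF·pyridine desilylation removes both secondary silyl ethers without base, so the enal and the exocyclic alkene should not isomerise and no stereocentre is affected.

Step 19
Reactants: 31
Product: 32 (1R,4S,5R,6R,10S)-7-formyl-2-methylidene-5-[(2S)-6-methylhept-5-en-2-yl]bicyclo[4.3.1]dec-7-ene-4,10-diyl diacetate (CNP0197379.1)
Conditions: Ac2O, pyridine, DMAP (cat.), CH2Cl2, rt
Reagents that add atoms: acetic anhydride, CC(=O)OC(C)=O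
Why: DMAP-catalysed acetylation of the two secondary alcohols completes the target with all six stereocentres as set earlier.

**Compound list**

1 | (S)-citronellic acid | OC(=O)C[C@@H](C)CCC=C(C)C | starting material
2 | (S)-4-benzyl-1,3-oxazolidin-2-one | O=C1OC[C@H](Cc2ccccc2)N1 | starting material
3 | (3S)-3,7-dimethyloct-6-enoic pivalic anhydride | CC(C)(C)C(=O)OC(=O)C[C@@H](C)CCC=C(C)C | intermediate
4 | (4S)-4-benzyl-3-[(3S)-3,7-dimethyloct-6-enoyl]-1,3-oxazolidin-2-one | O=C1OC[C@H](Cc2ccccc2)N1C(=O)C[C@@H](C)CCC=C(C)C | intermediate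
5 | tert-butyl bromoacetate | CC(C)(C)OC(=O)CBr | starting material
6 | sodium Z-enolate of 4 | [Na+].[O-]/C(=C\[C@@H](C)CCC=C(C)C)N1[C@@H](Cc2ccccc2)COC1=O | intermediate
7 | tert-butyl (3S,4S)-3-{[(4S)-4-benzyl-2-oxo-1,3-oxazolidin-3-yl]carbonyl}-4,8-dimethylnon-7-enoate | O=C1OC[C@H](Cc2ccccc2)N1C(=O)[C@H]([C@@H](C)CCC=C(C)C)CC(=O)OC(C)(C)C | intermediate
8 | tert-butyl (3S,4S)-3-(hydroxymethyl)-4,8-dimethylnon-7-enoate | OC[C@H]([C@@H](C)CCC=C(C)C)CC(=O)OC(C)(C)C | intermediate
9 | tert-butyl (3S,4S)-3-formyl-4,8-dimethylnon-7-enoate | O=C[C@H]([C@@H](C)CCC=C(C)C)CC(=O)OC(C)(C)C | intermediate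
10 | (S)-2-hydroxy-1,2,2-triphenylethyl acetate, (S)-HYTRA | CC(=O)O[C@@H](c1ccccc1)C(O)(c1ccccc1)c1ccccc1 | starting material
11 | dilithium enolate alkoxide of 10 | [Li+].[Li+].C=C([O-])O[C@@H](c1ccccc1)C([O-])(c1ccccc1)c1ccccc1 | intermediate
12 | 6-tert-butyl 1-[(1S)-2-hydroxy-1,2,2-triphenylethyl] (3S,4S)-3-hydroxy-4-[(2S)-6-methylhept-5-en-2-yl]hexanedioate | O=C(C[C@H](O)[C@H]([C@@H](C)CCC=C(C)C)CC(=O)OC(C)(C)C)O[C@@H](c1ccccc1)C(O)(c1ccccc1)c1ccccc1 | intermediate
13 | tert-butyl (3S,4S)-4-hydroxy-6-[methoxy(methyl)amino]-3-[(2S)-6-methylhept-5-en-2-yl]-6-oxohexanoate | CON(C)C(=O)C[C@H](O)[C@H]([C@@H](C)CCC=C(C)C)CC(=O)OC(C)(C)C | intermediate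
14 | tert-butyldimethylsilyl (3S,4S)-4-(TBSO)-6-[methoxy(methyl)amino]-3-[(2S)-6-methylhept-5-en-2-yl]-6-oxohexanoate | CON(C)C(=O)C[C@H](O[Si](C)(C)C(C)(C)C)[C@H]([C@@H](C)CCC=C(C)C)CC(=O)O[Si](C)(C)C(C)(C)C | intermediate
15 | (3S,4S)-4-(TBSO)-6-[methoxy(methyl)amino]-3-[(2S)-6-methylhept-5-en-2-yl]-6-oxohexanoic acid | CON(C)C(=O)C[C@H](O[Si](C)(C)C(C)(C)C)[C@H]([C@@H](C)CCC=C(C)C)CC(=O)O | intermediate
16 | S-phenyl (3S,4S)-4-(TBSO)-6-[methoxy(methyl)amino]-3-[(2S)-6-methylhept-5-en-2-yl]-6-oxohexanethioate | CON(C)C(=O)C[C@H](O[Si](C)(C)C(C)(C)C)[C@H]([C@@H](C)CCC=C(C)C)CC(=O)Sc1ccccc1 | intermediate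
17 | 1-acetyl-1H-benzotriazole | CC(=O)n1nnc2ccccc12 | starting material
18 | S-phenyl (3R,4S)-2-acetyl-4-(TBSO)-6-[methoxy(methyl)amino]-3-[(2S)-6-methylhept-5-en-2-yl]-6-oxohexanethioate (C2 epimers) | CON(C)C(=O)C[C@H](O[Si](C)(C)C(C)(C)C)[C@H]([C@@H](C)CCC=C(C)C)C(C(C)=O)C(=O)Sc1ccccc1 | intermediate
19 | (3S,4R)-5-formyl-3-(TBSO)-N-methoxy-N-methyl-4-[(2S)-6-methylhept-5-en-2-yl]-6-oxoheptanamide (C5 epimers, mainly enol) | CON(C)C(=O)C[C@H](O[Si](C)(C)C(C)(C)C)[C@H]([C@@H](C)CCC=C(C)C)C(C=O)C(C)=O | intermediate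
20 | (3S,4R)-3-(TBSO)-5-[(TBSO)methylidene]-N-methoxy-N-methyl-4-[(2S)-6-methylhept-5-en-2-yl]-6-oxoheptanamide (alkene geometry not fixed) | CON(C)C(=O)C[C@H](O[Si](C)(C)C(C)(C)C)[C@H]([C@@H](C)CCC=C(C)C)C(=CO[Si](C)(C)C(C)(C)C)C(C)=O | intermediate
21 | (3S,4R)-3,6-bis(TBSO)-5-[(E)-(TBSO)methylidene]-N-methoxy-N-methyl-4-[(2S)-6-methylhept-5-en-2-yl]hept-6-enamide | CON(C)C(=O)C[C@H](O[Si](C)(C)C(C)(C)C)[C@H]([C@@H](C)CCC=C(C)C)/C(=C\O[Si](C)(C)C(C)(C)C)C(=C)O[Si](C)(C)C(C)(C)C | intermediate
22 | vinylmagnesium bromide | C=C[Mg]Br | starting material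
23 | bromomagnesium alkoxide of the N-methoxy-N-methyl hemiaminal from 21 and 22 | C=CC(O[Mg]Br)(N(C)OC)C[C@H](O[Si](C)(C)C(C)(C)C)[C@H]([C@@H](C)CCC=C(C)C)/C(=C\O[Si](C)(C)C(C)(C)C)C(=C)O[Si](C)(C)C(C)(C)C | intermediate
24 | (5S,6R)-5,8-bis(TBSO)-7-[(E)-(TBSO)methylidene]-6-[(2S)-6-methylhept-5-en-2-yl]nona-1,8-dien-3-one (cycloaddition precursor) | C=CC(=O)C[C@H](O[Si](C)(C)C(C)(C)C)[C@H]([C@@H](C)CCC=C(C)C)/C(=C\O[Si](C)(C)C(C)(C)C)C(=C)O[Si](C)(C)C(C)(C)C | intermediate
25 | (1S,4S,5R,10S)-4,7,10-tris(TBSO)-5-[(2S)-6-methylhept-5-en-2-yl]bicyclo[4.3.1]dec-6-en-2-one (cycloadduct) | O=C1C[C@H](O[Si](C)(C)C(C)(C)C)[C@H]([C@@H](C)CCC=C(C)C)C2=C(O[Si](C)(C)C(C)(C)C)CC[C@H]1[C@@H]2O[Si](C)(C)C(C)(C)C | intermediate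
26 | (1R,4S,5R,10S)-4,7,10-tris(TBSO)-2-methylidene-5-[(2S)-6-methylhept-5-en-2-yl]bicyclo[4.3.1]dec-6-ene | C=C1C[C@H](O[Si](C)(C)C(C)(C)C)[C@H]([C@@H](C)CCC=C(C)C)C2=C(O[Si](C)(C)C(C)(C)C)CC[C@H]1[C@@H]2O[Si](C)(C)C(C)(C)C | intermediate
27 | (1R,4S,5R,6S,10S)-4,10-bis(TBSO)-2-methylidene-5-[(2S)-6-methylhept-5-en-2-yl]bicyclo[4.3.1]decan-7-one | C=C1C[C@H](O[Si](C)(C)C(C)(C)C)[C@H]([C@@H](C)CCC=C(C)C)[C@@H]2C(=O)CC[C@H]1[C@@H]2O[Si](C)(C)C(C)(C)C | intermediate
28 | potassium C7–C8 enolate of 27 | [K+].C=C1C[C@H](O[Si](C)(C)C(C)(C)C)[C@H]([C@@H](C)CCC=C(C)C)[C@@H]2C([O-])=CC[C@H]1[C@@H]2O[Si](C)(C)C(C)(C)C | intermediate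
29 | (1R,4S,5R,6S,10S)-4,10-bis(TBSO)-2-methylidene-5-[(2S)-6-methylhept-5-en-2-yl]bicyclo[4.3.1]dec-7-en-7-yl trifluoromethanesulfonate | C=C1C[C@H](O[Si](C)(C)C(C)(C)C)[C@H]([C@@H](C)CCC=C(C)C)[C@@H]2C(OS(=O)(=O)C(F)(F)F)=CC[C@H]1[C@@H]2O[Si](C)(C)C(C)(C)C | intermediate
30 | (1R,4S,5R,6R,10S)-4,10-bis(TBSO)-2-methylidene-5-[(2S)-6-methylhept-5-en-2-yl]bicyclo[4.3.1]dec-7-ene-7-carbaldehyde | C=C1C[C@H](O[Si](C)(C)C(C)(C)C)[C@H]([C@@H](C)CCC=C(C)C)[C@@H]2C(C=O)=CC[C@H]1[C@@H]2O[Si](C)(C)C(C)(C)C | intermediate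
31 | (1R,4S,5R,6R,10S)-4,10-dihydroxy-2-methylidene-5-[(2S)-6-methylhept-5-en-2-yl]bicyclo[4.3.1]dec-7-ene-7-carbaldehyde | C=C1C[C@H](O)[C@H]([C@@H](C)CCC=C(C)C)[C@@H]2C(C=O)=CC[C@H]1[C@@H]2O | intermediate
32 | (1R,4S,5R,6R,10S)-7-formyl-2-methylidene-5-[(2S)-6-methylhept-5-en-2-yl]bicyclo[4.3.1]dec-7-ene-4,10-diyl diacetate | C=C1C[C@H](OC(C)=O)[C@H]([C@@H](C)CCC=C(C)C)[C@@H]2C(C=O)=CC[C@H]1[C@@H]2OC(C)=O | target

**Step count**

Total step count: 19. Longest linear sequence: 19 steps (from 1; all other inputs are commercial reagents).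

**Steps most likely to fail**

Step 13. The two diene faces may not be distinguished well enough, because the C7 silyloxy group also flanks C5 and can offset the allylic-strain bias from the C10 side; the dienol silyl ethers may also be lost thermally before ring closure. The fallback replaces thermal, substrate-controlled cycloaddition by a catalyst-controlled, Lewis-acid-activated one. Starting from 24, the enone is activated at −78 °C in CH2Cl2 by a triflimide-protonated oxazaborolidine (cationic boron Lewis acid of the CBS type). The catalyst enantiomer is chosen so that it blocks the enone face leading to the unwanted adduct. Silyloxydienes and vinyl ketones are established partners for this catalyst class, and the low temperature removes the thermal decomposition pathways. The fallback comes back to the route at 25 and makes no new compound (F0).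

Step 12. The released N,O-dimethylhydroxylamine may add in conjugate fashion to the new vinyl ketone, and the dienol silyl ethers may be protodesilylated during the quench. The fallback builds the enone by reduction, addition and oxidation, so that no amine is present once a Michael acceptor exists. Starting from 21, iBu2AlH at −78 °C (aqueous potassium sodium tartrate work-up) should give (3S,4R)-3,6-bis(TBSO)-5-[(E)-(TBSO)methylidene]-4-[(2S)-6-methylhept-5-en-2-yl]hept-6-enal F1. Addition of CH2=CHMgBr should give (5S,6R)-5,8-bis(TBSO)-7-[(E)-(TBSO)methylidene]-6-[(2S)-6-methylhept-5-en-2-yl]nona-1,8-dien-3-ol F2 as a mixture of carbinol epimers, which does not matter. Oxidation with activated MnO2 in CH2Cl2/toluene then gives 24, where the fallback rejoins the route; the solution can be diluted and heated directly for step 13.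

Step 9. C-acylation at C6 may be slow or give O-acylation, because C6 sits next to the fully substituted C5 and the Weinreb amide can compete for MgBr2. The fallback moves the acetylation to the aldehyde oxidation level (Stork enamine acylation). Starting from 16, Fukuyama reduction (Et3SiH, Pd/C) should give (3S,4S)-3-(TBSO)-N-methoxy-N-methyl-4-[(2S)-6-methylhept-5-en-2-yl]-6-oxohexanamide F3. Pyrrolidine with K2CO3 should convert it into the (E)-pyrrolidine enamine (3S,4R)-3-(TBSO)-N-methoxy-N-methyl-4-[(2S)-6-methylhept-5-en-2-yl]-6-(pyrrolidin-1-yl)hex-5-enamide F4. Acetyl chloride with Et3N should acylate the enamine carbon to give the vinylogous amide (3S,4R)-3-(TBSO)-N-methoxy-N-methyl-4-[(2S)-6-methylhept-5-en-2-yl]-6-oxo-5-(pyrrolidin-1-ylmethylidene)heptanamide F5. Hydrolysis with aqueous acetic acid/sodium acetate gives 19, where the fallback rejoins the route.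

**Further compounds**

F0 | step 13 | none | none
F1 | step 12 | (3S,4R)-3,6-bis(TBSO)-5-[(E)-(TBSO)methylidene]-4-[(2S)-6-methylhept-5-en-2-yl]hept-6-enal | O=CC[C@H](O[Si](C)(C)C(C)(C)C)[C@H]([C@@H](C)CCC=C(C)C)/C(=C\O[Si](C)(C)C(C)(C)C)C(=C)O[Si](C)(C)C(C)(C)C
F2 | step 12 | (5S,6R)-5,8-bis(TBSO)-7-[(E)-(TBSO)methylidene]-6-[(2S)-6-methylhept-5-en-2-yl]nona-1,8-dien-3-ol (C3 epimers) | C=CC(O)C[C@H](O[Si](C)(C)C(C)(C)C)[C@H]([C@@H](C)CCC=C(C)C)/C(=C\O[Si](C)(C)C(C)(C)C)C(=C)O[Si](C)(C)C(C)(C)C
F3 | step 9 | (3S,4S)-3-(TBSO)-N-methoxy-N-methyl-4-[(2S)-6-methylhept-5-en-2-yl]-6-oxohexanamide | CON(C)C(=O)C[C@H](O[Si](C)(C)C(C)(C)C)[C@H]([C@@H](C)CCC=C(C)C)CC=O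
F4 | step 9 | (3S,4R,5E)-3-(TBSO)-N-methoxy-N-methyl-4-[(2S)-6-methylhept-5-en-2-yl]-6-(pyrrolidin-1-yl)hex-5-enamide | CON(C)C(=O)C[C@H](O[Si](C)(C)C(C)(C)C)[C@H]([C@@H](C)CCC=C(C)C)/C=C/N1CCCC1
F5 | step 9 | (3S,4R)-3-(TBSO)-N-methoxy-N-methyl-4-[(2S)-6-methylhept-5-en-2-yl]-6-oxo-5-(pyrrolidin-1-ylmethylidene)heptanamide | CON(C)C(=O)C[C@H](O[Si](C)(C)C(C)(C)C)[C@H]([C@@H](C)CCC=C(C)C)C(=CN1CCCC1)C(C)=O
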